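## Structural features

The target (C28H32O10) is achiral: it has no stereocentre and no stereogenic double bond, so no stereocentres stand next to each other and the whole problem is one of connectivity. Ring A is a hexasubstituted benzene of the acylphloroglucinol type, with the 2-methylpropanoyl group at C1, hydroxyls at C2, C4 and C6, and a CH2 bridge at each of C3 and C5. Each bridge ends at C3 of an identical 6-ethyl-4-hydroxy-5-methyl-2H-pyran-2-one (rings B and C), so every bridge carbon lies between a phenol carbon of ring A and the enol carbon of a vinylogous acid. The fragile parts are the two lactones (opened by hydroxide and alkoxides), the doubly activated CH2 bridges (able to fragment and recombine through quinone-methide-like species in acid or base), the air-sensitive polyphenol and the enolisable ketone. The real difficulty is to attach two identical pyranonylmethyl units to the two most crowded carbons of ring A, at the CH2 oxidation level, without oligomers and without confusing the oxygens. The key step exploits that C3 and C5 of ring A, each flanked by two oxygens, are the only unsubstituted positions of the acylated tri-O-methyl ether, so two iodine atoms mark them unambiguously and become C–Zn bonds, while the CH2–Cl group on C3 of the O-benzylated pyranone behaves as an electron-rich benzylic chloride towards zerovalent palladium.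

## Logic of the disconnections

15 to 14: five O–C bonds are cut (three O–CH3 on ring A, two O–CH2Ph on rings B and C). Free phenols and enols would quench any organometallic and open the bridge-scrambling pathways, so all five are masked. The gain is an intermediate without acidic protons. The demand is that one Lewis acid treatment removes five ethers without touching bridges or lactones.

14 to 13 and two molecules of 12: the two aryl–CH2 bonds are cut. They are identical, they sit at the two oxygen-flanked carbons, and cutting them splits the molecule into one arene and one pyranone used twice. The hexasubstituted ring A is reduced to a dimetalated arene, and the bridge carbon arrives as CH2. The demand is two successive sp2–sp3 couplings at di-ortho-substituted carbons, at the CH2 carbon of the electrophile and not at its C4.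

13 to 4: the two C–Zn bonds are cut back to C–I bonds. Zinc is chosen because it tolerates the ketone. Halogen–magnesium exchange is not relied on: a second exchange on an already magnesiated ring is very slow, and a Grignard-type intermediate could enolise the ketone. The demand is insertion of the metal into two electron-rich, hindered C–I bonds.

4 to 3: the two C–I bonds are cut. Only two ring CH positions remain in 3, so the halogenation cannot go to a wrong site. The demand is a second iodination on a ring that already carries one iodine and an acyl group.

3 to 1 and 2: the aryl–C(=O) bond is cut. The threefold symmetry of 1 makes the site of acylation irrelevant. The demand is monoacylation without loss of a methyl ether next to the new carbonyl.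

12 to 10 (through 11): the C–Cl bond is cut back to C–OH. The chloride is too labile to carry, so it is made last from the stable alcohol. The demand is activation under non-acidic conditions that spare the benzyl ether.

10 to 9: the CH2OH group is traced to CHO. The one-carbon unit enters at the aldehyde level because C3 of the pyranone is easily formylated. The demand is 1,2-reduction of an aldehyde that is part of a push–pull dienyl system.

9 to 8: the C4–O bond is cut, leaving chloride at C4. Alkylation of a 3-formyl-4-hydroxypyranone anion would be ambident (three oxygens and C3), whereas substitution at C4 can put the benzyl group on one oxygen only. The demand is attack at C4 in preference to the lactone carbonyl and the aldehyde.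

8 to 7: the C3–CHO bond and the C4–Cl bond are cut together. One chloroiminium reagent does both jobs. The demand is reaction at C3 and at the C4 oxygen without attack on the 5-methyl and 6-ethyl groups.

7 to 5 and 6: the C4–C5 and O1–C2 bonds of the pyranone are cut. Ring B/C is thus reduced to a symmetrical ketone and a three-carbon bis-electrophile. The demand is that the product, itself nucleophilic at C3, does not react further.

## Other disconnections considered

Alternative 1: The cut lies inside rings B and C: the C5–C6 bond of each pyranone and, one step later, each lactone O1–C2 bond, so both heterocycles are unrolled into open triketide ester chains on the ring A CH2 groups. In the forward direction the bis(β-keto ester) A2 would be converted by a lithium amide base into its bis-dianion and acylated at both γ-carbons by N-methoxy-N-methylpropanamide A3 to give A1. Lactonisation of both chains and cleavage of the three methyl ethers would follow.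
- In favour: the aryl–CH2 bonds come from ordinary enolate alkylation, no transition metal or organometallic next to the ketone is needed, the pyranone hydroxyls never need protection, and the stereoisomer mixture in A1 is harmless because every stereocentre becomes sp2 on cyclisation.
- Against: A2 has four acidic sites besides the enolisable 2-methylpropanoyl group, and each acylation product is more acidic than its precursor, so uneven acylation of the two arms is the obvious hazard. The whole linear sequence is carried on the arene.
- Comparison: on structure, A1 holds the full carbon skeleton as 14 does, but with both heterocycles still to be closed. On mechanism, polar enolate chemistry replaces palladium catalysis, and in avoiding the labile chloride 12 and any O-protection of the pyranones the alternative is the better plan. The end game is equal, since the same three aryl methyl ethers must be cleaved. The step count is about equal, but the alternative is less convergent and its two-directional step comes late.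

Alternative 2: Three bonds of ring A are cut, so the benzene ring is built and not functionalised. In the forward direction the cyclobutenone A5 and ethoxyacetylene A6 would be heated. A four-electron ring opening to a vinylketene, [2+2] addition of the electron-rich alkyne, a second ring opening and a six-electron electrocyclisation would give the phenol A4.
- In favour: the substitution pattern is set by the annulation, the three oxygens come out differentiated, and neither metal nor halogen markers are needed.
- Against: A4 still lacks the 2-methylpropanoyl group, which would have to be put on the single free ring CH by Friedel–Crafts or Fries chemistry in the presence of benzyl ethers. A5 is not a simple building block, since both arms must be in place before a ketene dimerisation and an O-benzylation. The 2-pyranone rings are themselves dienes that could engage the alkyne on heating, and the O-ethyl group needs a Lewis acid as strong as that for methyl ethers.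
- Comparison: on structure, regiocontrol is the equal of the chosen plan (both are unambiguous), and the alternative is better in needing no organometallic beside a ketone. On mechanism, a thermal pericyclic cascade replaces cross-coupling and has no catalyst to be inhibited. On step economy it is worse: a C-acylation follows the key step, and the path to A5 is longer than the five steps to 12.

Alternative 3: Two bonds of ring A are cut: the bond between the acyl-bearing carbon and its oxygenated neighbour, and the bond between the third oxygenated carbon and the adjacent bridge-bearing carbon. In the forward direction the diene A8 would combine with the ynone A9. Diene C4 would bond to the ethoxy-bearing alkyne carbon and diene C1 to the acyl-bearing one, and loss of the silylated methanol unit would aromatise the ring to A7.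
- In favour: the ketone and all three oxygens arrive in the ring-forming step, two phenols are already free, and only one ethyl and two benzyl ethers remain.
- Against: A8 is crowded at both reacting termini and sensitive to hydrolysis. It has to be made from the β-keto ester A10, which must first receive two pyranonylmethyl arms at two different carbons. A9 has to be prepared, and a hindered diene of this kind may stop at an open Michael-type adduct.
- Comparison: on structure, the alternative is the better plan in installing the acyl group without a later metalation and in leaving fewer ethers to cleave. On mechanism, its regiochemistry rests on electronic matching of diene and ynone, whereas in the chosen plan it rests on fixed halogen positions; these are equal in principle, but matching is less certain for a crowded diene. On step economy it is worse: an electrophile such as 12 is still needed twice, and alkylations, double silylation, annulation and deprotection exceed steps 3 to 9.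

Key step: step 8

Remark on the chemistry: the dimetalated arene 13 carries two C–Zn bonds on one ring (an arene-1,3-diyl dizinc reagent, not a diarylzinc). Because it is made by zinc insertion into C–I bonds it is written as the bis(zinc iodide) solvated by LiCl, the halide on zinc being a spectator ligand.

## Route

Step 1
Reactants: 1 1,3,5-trimethoxybenzene; 2 2-methylpropanoyl chloride (isobutyryl chloride)
Product: 3 2-methyl-1-(2,4,6-trimethoxyphenyl)propan-1-one
Conditions: SnCl4, CH2Cl2, −10 °C to 0 °C
Reagents that add atoms: none
Why: Friedel–Crafts acylation; all ring CH positions of 1 are equivalent and strongly nucleophilic, and the ketone deactivates the ring against a second acylation. SnCl4 at low temperature is chosen over AlCl3 so that the methoxy group next to the new carbonyl should not be cleaved.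

Step 2
Reactants: 3 2-methyl-1-(2,4,6-trimethoxyphenyl)propan-1-one
Product: 4 1-(3,5-diiodo-2,4,6-trimethoxyphenyl)-2-methylpropan-1-one
Conditions: N-iodosuccinimide (2.2 equiv), CF3CO2H (cat.), MeCN, rt
Reagents that add atoms: N-iodosuccinimide, O=C1CCC(=O)N1I
Why: Electrophilic aromatic iodination; the only two ring CH positions left, each between two methoxy groups, remain strongly activated, so both should be iodinated. The hindered, slowly enolising ketone should not be iodinated at its α-carbon.

Step 3
Reactants: 5 pentan-3-one; 6 malonyl dichloride
Product: 7 6-ethyl-4-hydroxy-5-methyl-2H-pyran-2-one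
Conditions: neat, rt, 48 h, HCl swept out with N2; then aq. NaHCO3 extraction and acidification
Reagents that add atoms: none
Why: Acylation–lactonisation of a ketone by malonyl dichloride, a known route to 6-substituted 4-hydroxy-2-pyranones: the enol of 5 is C-acylated and the enol oxygen of the resulting β-diketone closes the lactone on the second acid chloride. 5 is symmetrical, so only one regioisomer can form.

Step 4
Reactants: 7 6-ethyl-4-hydroxy-5-methyl-2H-pyran-2-one
Product: 8 4-chloro-6-ethyl-5-methyl-2-oxo-2H-pyran-3-carbaldehyde
Conditions: POCl3 (2.5 equiv), DMF, 0 °C to 50 °C; then ice, aq. NaOAc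
Reagents that add atoms: N,N-dimethylformamide, CN(C)C=O; phosphoryl chloride, O=P(Cl)(Cl)Cl; water, O
Why: Vilsmeier–Haack chloroformylation, as known for 4-hydroxycoumarin and 4-hydroxy-6-methyl-2-pyranone: the chloroiminium reagent attacks the nucleophilic enol carbon C3 and turns the vinylogous-acid hydroxyl at C4 into chloride, and hydrolysis on work-up gives the aldehyde. A limited excess of reagent and moderate temperature should spare the 5-methyl and 6-ethyl groups.

Step 5
Reactants: 8 4-chloro-6-ethyl-5-methyl-2-oxo-2H-pyran-3-carbaldehyde
Product: 9 4-(benzyloxy)-6-ethyl-5-methyl-2-oxo-2H-pyran-3-carbaldehyde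
Conditions: BnOH (1.2 equiv), K2CO3 (anhydrous), MeCN, 0 °C to rt
Reagents that add atoms: benzyl alcohol, OCc1ccccc1
Why: Addition–elimination at C4, a vinylogous acid chloride activated by both the lactone and the formyl group, as known for β-chlorovinyl aldehydes such as 4-chloro-3-formylcoumarin with O-nucleophiles. Forming the C4–O bond this way places the benzyl group on the C4 oxygen only, which alkylation of an ambident 3-formyl-4-hydroxypyranone anion could not guarantee.

Step 6
Reactants: 9 4-(benzyloxy)-6-ethyl-5-methyl-2-oxo-2H-pyran-3-carbaldehyde
Product: 10 4-(benzyloxy)-6-ethyl-3-(hydroxymethyl)-5-methyl-2H-pyran-2-one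
Conditions: NaBH4, CeCl3·7H2O, MeOH/THF, −40 °C
Reagents that add atoms: none
Why: Luche reduction; CeCl3 activates the carbonyl and converts NaBH4 into harder alkoxyborohydrides, so 1,2-addition to the aldehyde should outrun conjugate addition at C4 or C6 and attack on the lactone.

Step 7
Reactants: 10 4-(benzyloxy)-6-ethyl-3-(hydroxymethyl)-5-methyl-2H-pyran-2-one
Product: 12 4-(benzyloxy)-3-(chloromethyl)-6-ethyl-5-methyl-2H-pyran-2-one, via pyranonylmethyl methanesulfonate 11 (not isolated)
Conditions: MsCl, 2,4,6-collidine, LiCl, DMF, 0 °C; aqueous work-up only, used at once
Reagents that add atoms: lithium chloride, [Li+].[Cl-]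
Why: Sulfonylation followed by SN2 displacement of the mesylate by chloride under base-buffered conditions that spare the benzyl ether. The C4 oxygen activates the CH2 carbon like a para-alkoxybenzyl position, so displacement should be fast, and for the same reason 12 is not chromatographed or stored.

Step 8
Reactants: 4 1-(3,5-diiodo-2,4,6-trimethoxyphenyl)-2-methylpropan-1-one; 12 4-(benzyloxy)-3-(chloromethyl)-6-ethyl-5-methyl-2H-pyran-2-one (2.3 equiv)
Product: 14 3,3'-{[5-(2-methylpropanoyl)-2,4,6-trimethoxy-1,3-phenylene]bis(methylene)}bis[4-(benzyloxy)-6-ethyl-5-methyl-2H-pyran-2-one], via arenediylbis(zinc iodide) 13 (not isolated)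
Conditions: Zn dust (activated with BrCH2CH2Br and Me3SiCl), LiCl, THF, 50 °C; solution of 13 cannulated off excess Zn; then 12, Pd(OAc)2 (5 mol%), SPhos (2-dicyclohexylphosphino-2′,6′-dimethoxybiphenyl, 10 mol%), THF, 25 °C to 50 °C
Reagents that add atoms: none
Why: Zinc inserts into both C–I bonds of 4 (LiCl keeps the arylzinc iodide in solution), a non-basic metalation that leaves the enolisable ketone untouched and gives 13 with the metal exactly at the two carbons marked by iodine. Pd(OAc)2 is reduced in the flask to zerovalent palladium, which adds oxidatively to the C–Cl bond of 12 to give a pyranonylmethyl chloride complex of divalent palladium; transmetalation from a C–Zn site and reductive elimination then form the aryl–CH2 bond, and the cycle runs again at the second C–Zn site. The closest known reaction type is the Negishi coupling of arylzinc halides with benzylic chlorides to diarylmethanes, here used twice on one arene-1,3-diyl dizinc reagent. No ring is closed and no stereocentre is formed. Site selectivity on ring A needs no control beyond the halogen positions, since C–Zn bonds exist only at C3 and C5. The selectivity that matters is coupling at the CH2 carbon and not at C4 of the pyranone: reductive elimination from the σ-bound (η1) pyranonylmethyl ligand gives the CH2-linked product, whereas bond formation at C4 would create a quaternary carbon and break the pyranone conjugation. The bulky, electron-rich biarylphosphine is chosen because both C–Zn carbons are flanked by two methoxy groups; it should speed transmetalation and reductive elimination enough to suppress homocoupling of 12. Metallic zinc is removed before 12 is added so that it cannot insert into the reactive C–Cl bond.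

Step 9
Reactants: 14 3,3'-{[5-(2-methylpropanoyl)-2,4,6-trimethoxy-1,3-phenylene]bis(methylene)}bis[4-(benzyloxy)-6-ethyl-5-methyl-2H-pyran-2-one]
Product: 15 3,3'-{[2,4,6-trihydroxy-5-(2-methylpropanoyl)-1,3-phenylene]bis(methylene)}bis(6-ethyl-4-hydroxy-5-methyl-2H-pyran-2-one) (CNP0277086.0)
Conditions: BBr3 (10 equiv), CH2Cl2, −78 °C to rt; then MeOH, H2O, 0 °C
Reagents that add atoms: none
Why: Lewis acid ether cleavage (O–B complexation, then bromide attack at the methyl or benzyl carbon); the benzyl ethers and the two methoxy groups ortho to the ketone (chelation) should go first, and the third methoxy group, twisted out of the ring plane by its two ortho substituents, should follow at rt. Low temperature and a cold quench limit acid-promoted reactions at the CH2 bridges; the target has no stereocentre to set.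

## Compound list

1 | 1,3,5-trimethoxybenzene | COc1cc(OC)cc(OC)c1 | starting material
2 | 2-methylpropanoyl chloride (isobutyryl chloride) | CC(C)C(Cl)=O | starting material
3 | 2-methyl-1-(2,4,6-trimethoxyphenyl)propan-1-one | CC(C)C(=O)c1c(OC)cc(OC)cc1OC | intermediate
4 | 1-(3,5-diiodo-2,4,6-trimethoxyphenyl)-2-methylpropan-1-one | CC(C)C(=O)c1c(OC)c(I)c(OC)c(I)c1OC | intermediate
5 | pentan-3-one | CCC(=O)CC | starting material
6 | malonyl dichloride | ClC(=O)CC(Cl)=O | starting material
7 | 6-ethyl-4-hydroxy-5-methyl-2H-pyran-2-one | CCc1oc(=O)cc(O)c1C | intermediate
8 | 4-chloro-6-ethyl-5-methyl-2-oxo-2H-pyran-3-carbaldehyde | CCc1oc(=O)c(C=O)c(Cl)c1C | intermediate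
9 | 4-(benzyloxy)-6-ethyl-5-methyl-2-oxo-2H-pyran-3-carbaldehyde | CCc1oc(=O)c(C=O)c(OCc2ccccc2)c1C | intermediate
10 | 4-(benzyloxy)-6-ethyl-3-(hydroxymethyl)-5-methyl-2H-pyran-2-one | CCc1oc(=O)c(CO)c(OCc2ccccc2)c1C | intermediate
11 | [4-(benzyloxy)-6-ethyl-5-methyl-2-oxo-2H-pyran-3-yl]methyl methanesulfonate (not isolated) | CCc1oc(=O)c(COS(C)(=O)=O)c(OCc2ccccc2)c1C | intermediate
12 | 4-(benzyloxy)-3-(chloromethyl)-6-ethyl-5-methyl-2H-pyran-2-one | CCc1oc(=O)c(CCl)c(OCc2ccccc2)c1C | intermediate
13 | [5-(2-methylpropanoyl)-2,4,6-trimethoxy-1,3-phenylene]bis(zinc iodide), LiCl-solvated (not isolated) | CC(C)C(=O)c1c(OC)c([Zn]I)c(OC)c([Zn]I)c1OC | intermediate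
14 | 3,3'-{[5-(2-methylpropanoyl)-2,4,6-trimethoxy-1,3-phenylene]bis(methylene)}bis[4-(benzyloxy)-6-ethyl-5-methyl-2H-pyran-2-one] | CCc1oc(=O)c(Cc2c(OC)c(Cc3c(OCc4ccccc4)c(C)c(CC)oc3=O)c(OC)c(C(=O)C(C)C)c2OC)c(OCc2ccccc2)c1C | intermediate
15 | 3,3'-{[2,4,6-trihydroxy-5-(2-methylpropanoyl)-1,3-phenylene]bis(methylene)}bis(6-ethyl-4-hydroxy-5-methyl-2H-pyran-2-one), achiral | CCc1oc(=O)c(Cc2c(O)c(Cc3c(O)c(C)c(CC)oc3=O)c(O)c(C(=O)C(C)C)c2O)c(O)c1C | target

## Step count and least certain steps

Total step count: 9. Longest linear sequence: 7 steps (steps 3 to 9, from 5 and 6); the arene branch (steps 1 and 2) joins at step 8.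

Step 8 (key step). The most likely failure is incomplete insertion of zinc into the second C–I bond, because the first C–Zn bond makes an already electron-rich, doubly ortho-substituted ring richer still; coupling would then stop at one arm and the remaining site would be protonated on work-up. A second hazard is slow transmetalation of the hindered aryl group, which would give the pyranonylmethyl–palladium intermediate time to homocouple, or the zinc halide formed time to ionise the chloride. The fallback leaves cross-coupling altogether and sets out from 3 and 12. A Friedel–Crafts alkylation of the two free positions of 3 (C3 and C5 of ring A, still activated by three methoxy groups) with two equivalents of 12, promoted by ZnCl2 in CH2Cl2 or run in hexafluoropropan-2-ol, would return to the route at 14. The regiochemistry remains fixed because 3 has no other ring CH.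

Step 9. Cleavage of the third methyl ether (para to the ketone) may lag behind, and the longer exposure to BBr3 and HBr that it calls for invites acid-promoted fragmentation and recombination at the CH2 bridges or dehydrative ring closure between a phenol and a pyranone C4 hydroxyl. The fallback removes the protecting groups before the fragments are joined. It sets out from 3 and 7 and returns at 15.
- From 3, BBr3 in CH2Cl2 would give 2-methyl-1-(2,4,6-trihydroxyphenyl)propan-1-one F1, a demethylation that is harmless at this stage because no bridge is present.
- From 7, dimethylmethylideneammonium iodide (CH2=NMe2+ I−) in CH2Cl2 would give the Mannich base 3-[(dimethylamino)methyl]-6-ethyl-4-hydroxy-5-methyl-2H-pyran-2-one F2.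
- Heating F1 with two equivalents of F2 in dioxane would give 15 directly, by thermal loss of dimethylamine and conjugate addition of ring A carbons C3 and C5 to the methylidene pyrandione so formed. This is the known Mannich-type alkylation of acylphloroglucinols by 4-hydroxy-2-pyranones.
- Its own weakness is statistical formation of mono-adduct and of methylene-bridged pyranone dimer, which is why it is held in reserve.

Step 5 (and with it step 6). Benzyloxide may attack the lactone carbonyl (ring opening) or the aldehyde in competition with C4, and adventitious water would hydrolyse the C4–Cl bond back to the hydroxyl; in step 6 hydride could add in conjugate fashion at C4 with loss of the benzyloxy group. The fallback avoids both the chloro aldehyde and the hydride reduction. It sets out from 7 and returns at 10.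
- Mitsunobu O-benzylation of 7 (BnOH, PPh3, diisopropyl azodicarboxylate, THF) would give 4-(benzyloxy)-6-ethyl-5-methyl-2H-pyran-2-one F3.
- Ionic bromination at C3, the β-carbon of the enol ether (N-bromosuccinimide, MeCN, dark), would give 4-(benzyloxy)-3-bromo-6-ethyl-5-methyl-2H-pyran-2-one F4.
- Stille coupling of F4 with Bu3SnCH2OH (Pd(PPh3)4, dioxane, 90 °C) would give 10.

Step 3. The product is itself nucleophilic at C3 and may be acylated by further acid chloride, and slow enolisation of the ketone leaves time for the acid chloride to condense with itself, so the mass balance could be poor. The fallback replaces the free ketone by a preformed enol derivative. It sets out from 5 and returns at 7. Silylation of 5 (Me3SiCl, NaI, Et3N, MeCN) would give trimethyl(pent-2-en-3-yloxy)silane F5 as a mixture of double-bond isomers. Addition of F5 to 6 in Et2O at −78 °C, warming to rt and aqueous work-up would give 7, through the known reaction of silyl enol ethers with malonyl dichloride, in which C-acylation is faster and stops cleanly at the pyranone.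

## Further compounds

F0 | step 8 | none | none
F1 | step 9 | 2-methyl-1-(2,4,6-trihydroxyphenyl)propan-1-one | CC(C)C(=O)c1c(O)cc(O)cc1O
F2 | step 9 | 3-[(dimethylamino)methyl]-6-ethyl-4-hydroxy-5-methyl-2H-pyran-2-one | CCc1oc(=O)c(CN(C)C)c(O)c1C
F3 | step 5 | 4-(benzyloxy)-6-ethyl-5-methyl-2H-pyran-2-one | CCc1oc(=O)cc(OCc2ccccc2)c1C
F4 | step 5 | 4-(benzyloxy)-3-bromo-6-ethyl-5-methyl-2H-pyran-2-one | CCc1oc(=O)c(Br)c(OCc2ccccc2)c1C
F5 | step 3 | trimethyl(pent-2-en-3-yloxy)silane, mixture of double-bond isomers | CC=C(CC)O[Si](C)(C)C
A1 | alternative 1 | dimethyl 2,2'-{[5-(2-methylpropanoyl)-2,4,6-trimethoxy-1,3-phenylene]bis(methylene)}bis(4-methyl-3,5-dioxoheptanoate), mixture of stereoisomers | CC(C)C(=O)c1c(OC)c(CC(C(=O)OC)C(=O)C(C)C(=O)CC)c(OC)c(CC(C(=O)OC)C(=O)C(C)C(=O)CC)c1OC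
A2 | alternative 1 | dimethyl 2,2'-{[5-(2-methylpropanoyl)-2,4,6-trimethoxy-1,3-phenylene]bis(methylene)}bis(3-oxopentanoate), mixture of stereoisomers | CC(C)C(=O)c1c(OC)c(CC(C(=O)OC)C(=O)CC)c(OC)c(CC(C(=O)OC)C(=O)CC)c1OC
A3 | alternative 1 | N-methoxy-N-methylpropanamide | CCC(=O)N(C)OC
A4 | alternative 2 | 3,3'-{[2-(benzyloxy)-6-ethoxy-4-hydroxy-1,3-phenylene]bis(methylene)}bis[4-(benzyloxy)-6-ethyl-5-methyl-2H-pyran-2-one] | CCOc1cc(O)c(Cc2c(OCc3ccccc3)c(C)c(CC)oc2=O)c(OCc2ccccc2)c1Cc1c(OCc2ccccc2)c(C)c(CC)oc1=O
A5 | alternative 2 | 3-(benzyloxy)-2,4-bis{[4-(benzyloxy)-6-ethyl-5-methyl-2-oxo-2H-pyran-3-yl]methyl}cyclobut-2-en-1-one, racemic | O=C1C(Cc2c(OCc3ccccc3)c(C)c(CC)oc2=O)=C(OCc2ccccc2)C1Cc1c(OCc2ccccc2)c(C)c(CC)oc1=O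
A6 | alternative 2 | ethoxyacetylene (ethoxyethyne) | CCOC#C
A7 | alternative 3 | 3,3'-{[4-ethoxy-2,6-dihydroxy-5-(2-methylpropanoyl)-1,3-phenylene]bis(methylene)}bis[4-(benzyloxy)-6-ethyl-5-methyl-2H-pyran-2-one] | CCOc1c(C(=O)C(C)C)c(O)c(Cc2c(OCc3ccccc3)c(C)c(CC)oc2=O)c(O)c1Cc1c(OCc2ccccc2)c(C)c(CC)oc1=O
A8 | alternative 3 | 1-methoxy-1,3-bis(trimethylsilyloxy)buta-1,3-diene carrying a [4-(benzyloxy)-6-ethyl-5-methyl-2-oxo-2H-pyran-3-yl]methyl group at C2 and at C4, mixture of double-bond isomers | COC(O[Si](C)(C)C)=C(Cc1c(OCc2ccccc2)c(C)c(CC)oc1=O)C(O[Si](C)(C)C)=CCc1c(OCc2ccccc2)c(C)c(CC)oc1=O
A9 | alternative 3 | 1-ethoxy-4-methylpent-1-yn-3-one | CCOC#CC(=O)C(C)C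
A10 | alternative 3 | methyl 5-[4-(benzyloxy)-6-ethyl-5-methyl-2-oxo-2H-pyran-3-yl]-2-{[4-(benzyloxy)-6-ethyl-5-methyl-2-oxo-2H-pyran-3-yl]methyl}-3-oxopentanoate, racemic | COC(=O)C(Cc1c(OCc2ccccc2)c(C)c(CC)oc1=O)C(=O)CCc1c(OCc2ccccc2)c(C)c(CC)oc1=O
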